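**Plan**

- Retrosynthesis: the deoxybenzoin is cut at the C(=O)–CH2Ar bond to chromene aldehyde 10 and a 4-methoxybenzyl nucleophile. The pyran is then opened at O1–C2 and C3–C4 to dialdehyde 6 and isobutenylboronic acid 7. Finally 6 is traced through its two formyl C–C bonds and the central O–CH3 bond to phloroglucinol 1.
- Enabling feature: C5 (the OMe carbon) lies between C4a and C6, both carbon-substituted, and their outer neighbours C8a and C7 both carry oxygen. The benzene ring therefore has a local mirror plane through C5 and C8, which dialdehyde 6 reproduces exactly.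
- Forward order: both benzene rings are bought. Phloroglucinol is diformylated (regiochemistry fixed by symmetry), its two outer oxygens are masked, the oxygen between the formyl groups is methylated and the masks are removed. The pyran, the only ring formed, closes in step 5, and the side chain is joined last by Grignard addition and oxidation.
- A double formylation of 5-methoxyresorcinol is deliberately not used, because the ring carbon between its two hydroxyls would compete with the two carbons next to the methoxy group.
- Stereochemistry: the target has none; the two transient stereocentres (in 8 and 13) are formed racemic and erased.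

Key step: step 5

Remark: the target has no stereocentre and its only non-aromatic double bond is held cis in the ring, so it is one achiral compound and no enantiomer has to be selected.

**Step 1**
Reactants: 1 benzene-1,3,5-triol (phloroglucinol, anhydrous)
Product: 3 2,4,6-trihydroxybenzene-1,3-dicarbaldehyde, via bis-iminium salt 2 (not isolated)
Conditions: POCl3 (2.3 equiv), DMF (2.3 equiv), 1,4-dioxane, 0 °C → rt; then H2O, rt
Reagents that add atoms: N,N-dimethylformamide CN(C)C=O; water O
Why: Vilsmeier–Haack formylation, in which the chloroiminium ion attacks the threefold-activated ring twice (after the first attack the two free positions are still equivalent), the doubly iminium-substituted ring is too deactivated for a third attack, and aqueous hydrolysis of 2 should release the dialdehyde.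

**Step 2**
Reactants: 3 2,4,6-trihydroxybenzene-1,3-dicarbaldehyde
Product: 4 2-hydroxy-4,6-bis(methoxymethoxy)benzene-1,3-dicarbaldehyde
Conditions: MOMCl (2.1 equiv), i-Pr2NEt (2.5 equiv), CH2Cl2, 0 °C
Reagents that add atoms: chloromethyl methyl ether COCCl
Why: Williamson-type O-alkylation (MOM protection), expected at the two outer hydroxyls because each is para to one formyl group (more acidic) and flanked by a ring C–H (less hindered), whereas the hydroxyl between the two formyl groups is shielded on both sides and held in a carbonyl chelate, as in the familiar conversion of 2,4,6-trihydroxyaryl carbonyl compounds into 2-hydroxy-4,6-bis(MOM) ethers.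

**Step 3**
Reactants: 4 2-hydroxy-4,6-bis(methoxymethoxy)benzene-1,3-dicarbaldehyde
Product: 5 2-methoxy-4,6-bis(methoxymethoxy)benzene-1,3-dicarbaldehyde
Conditions: MeI (3 equiv), K2CO3, DMF, 40 °C
Reagents that add atoms: iodomethane CI
Why: Williamson etherification, in which carbonate in warm DMF opens the chelate of the one remaining phenol and its oxygen is methylated, while the MOM acetals and the non-enolisable aldehydes are inert to the base.

**Step 4**
Reactants: 5 2-methoxy-4,6-bis(methoxymethoxy)benzene-1,3-dicarbaldehyde
Product: 6 4,6-dihydroxy-2-methoxybenzene-1,3-dicarbaldehyde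
Conditions: HCl (3 M in MeOH), 45 °C; then H2O
Reagents that add atoms: none
Why: Acid-catalysed acetal cleavage (transacetalisation of both MOM ethers to dimethoxymethane), which the aryl methyl ether should survive because it needs a Lewis acid or hot HBr, any aldehyde dimethyl acetal reverting on the aqueous work-up.

**Step 5**
Reactants: 6 4,6-dihydroxy-2-methoxybenzene-1,3-dicarbaldehyde; 7 (2-methylprop-1-en-1-yl)boronic acid
Product: 10 7-hydroxy-5-methoxy-2,2-dimethyl-2H-chromene-6-carbaldehyde, via Petasis aminophenol 8 (not isolated), via o-quinone methide 9 (not isolated)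
Conditions: 7 (1.0 equiv), Bn2NH (1.0 equiv), 1,4-dioxane, rt → 90 °C
Reagents that add atoms: none
Why: Dibenzylamine condenses with one formyl group to an iminium ion, the neighbouring phenol binds the boronic acid as a boronate, and the 2-methylprop-1-enyl group migrates intramolecularly from boron to the iminium carbon (new C4–C3 bond) to give aminophenol 8. At 90 °C 8 loses dibenzylamine, which is thereby regenerated, to give o-quinone methide 9, and 9 closes the six-membered pyran by a thermal disrotatory oxa-6π electrocyclisation (new O1–C2 bond, the only ring formed). The closest known reaction type is the amine-promoted Petasis borono-Mannich condensation of salicylaldehydes with alkenylboronic acids that ends in 2H-chromenes. No stereocentre remains, since the aminated carbon of 8 is racemic and becomes sp2 and C2 carries two methyl groups. The step needs a single annulation at a defined oxygen: each formyl group has only one ortho-hydroxyl (its other neighbour is the methoxy carbon), the two formyl/hydroxyl pairs are mirror images so either one leads to 10, and a second annulation should be held back by one equivalent of 7 and by the lower electrophilicity of the remaining formyl group on the more electron-rich chromene.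

**Step 6**
Reactants: 10 7-hydroxy-5-methoxy-2,2-dimethyl-2H-chromene-6-carbaldehyde; 11 4-methoxybenzyl chloride
Product: 13 rac-1-(7-hydroxy-5-methoxy-2,2-dimethyl-2H-chromen-6-yl)-2-(4-methoxyphenyl)ethan-1-ol, via 4-methoxybenzylmagnesium chloride 12 (not isolated)
Conditions: Mg, Et2O, 0 °C (11 → 12, 3 equiv); then 10, THF, −20 → 0 °C; aq. NH4Cl
Reagents that add atoms: none
Why: Grignard 1,2-addition, in which the first equivalent of 12 deprotonates the phenol, the magnesium phenoxide chelates and activates the neighbouring formyl group and a further equivalent adds to it, the carbinol centre being formed racemic and removed in step 7.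

**Step 7**
Reactants: 13 rac-1-(7-hydroxy-5-methoxy-2,2-dimethyl-2H-chromen-6-yl)-2-(4-methoxyphenyl)ethan-1-ol
Product: 14 1-(7-hydroxy-5-methoxy-2,2-dimethyl-2H-chromen-6-yl)-2-(4-methoxyphenyl)ethan-1-one
Conditions: activated MnO2 (15 equiv), CH2Cl2, rt
Reagents that add atoms: none
Why: Manganese dioxide oxidation of a benzylic alcohol, in which the electron-rich aryl carbinol is oxidised on the solid surface under neutral conditions that should spare the phenol and the chromene double bond and avoid acid-induced dehydration to the stilbene, the ketone being stabilised by its hydrogen bond to the 7-hydroxyl.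

**Compound list**

1 | benzene-1,3,5-triol (phloroglucinol) | Oc1cc(O)cc(O)c1 | starting material
2 | (2,4,6-trihydroxy-1,3-phenylene)bis(N,N-dimethylmethaniminium) dichloride | C[N+](C)=Cc1c(O)cc(O)c(C=[N+](C)C)c1O.[Cl-].[Cl-] | intermediate
3 | 2,4,6-trihydroxybenzene-1,3-dicarbaldehyde | O=Cc1c(O)cc(O)c(C=O)c1O | intermediate
4 | 2-hydroxy-4,6-bis(methoxymethoxy)benzene-1,3-dicarbaldehyde | COCOc1cc(OCOC)c(C=O)c(O)c1C=O | intermediate
5 | 2-methoxy-4,6-bis(methoxymethoxy)benzene-1,3-dicarbaldehyde | COCOc1cc(OCOC)c(C=O)c(OC)c1C=O | intermediate
6 | 4,6-dihydroxy-2-methoxybenzene-1,3-dicarbaldehyde | COc1c(C=O)c(O)cc(O)c1C=O | intermediate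
7 | (2-methylprop-1-en-1-yl)boronic acid | CC(C)=CB(O)O | starting material
8 | rac-5-[1-(dibenzylamino)-3-methylbut-2-en-1-yl]-2,4-dihydroxy-6-methoxybenzaldehyde | COc1c(C=O)c(O)cc(O)c1C(C=C(C)C)N(Cc2ccccc2)Cc3ccccc3 | intermediate
9 | (3Z)-6-hydroxy-2-methoxy-3-(3-methylbut-2-en-1-ylidene)-4-oxocyclohexa-1,5-diene-1-carbaldehyde | C(/C=C(C)C)=C1/C(=O)C=C(O)C(C=O)=C1OC | intermediate
10 | 7-hydroxy-5-methoxy-2,2-dimethyl-2H-chromene-6-carbaldehyde | COc1c(C=O)c(O)cc2OC(C)(C)C=Cc12 | intermediate
11 | 4-methoxybenzyl chloride | COc1ccc(CCl)cc1 | starting material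
12 | 4-methoxybenzylmagnesium chloride | COc1ccc(C[Mg]Cl)cc1 | intermediate
13 | rac-1-(7-hydroxy-5-methoxy-2,2-dimethyl-2H-chromen-6-yl)-2-(4-methoxyphenyl)ethan-1-ol | COc1ccc(CC(O)c2c(O)cc3c(c2OC)C=CC(C)(C)O3)cc1 | intermediate
14 | 1-(7-hydroxy-5-methoxy-2,2-dimethyl-2H-chromen-6-yl)-2-(4-methoxyphenyl)ethan-1-one | COc1ccc(CC(=O)c2c(O)cc3c(c2OC)C=CC(C)(C)O3)cc1 | target

**Step count and risks**

Total steps: 7. Longest linear sequence: 7 steps (1 → 14); the Grignard reagent 12 is made within step 6.

Steps most likely to fail:

1. Step 2. The etherification may lose site selectivity, with the hydroxyl between the formyl groups being alkylated in competition with the second outer hydroxyl; this would lead to the unsymmetrical methyl ether after step 3. The fallback sets out from 3 and selects by size and neutral methylation instead of by acidity. Silylation with TIPSCl (2.05 equiv) and imidazole in DMF at 0 °C should reach only the two outer, singly flanked hydroxyls and give 2-hydroxy-4,6-bis(triisopropylsilyloxy)benzene-1,3-dicarbaldehyde F1. Mitsunobu methylation of the remaining acidic phenol (MeOH, PPh3, DIAD, THF, 0 °C → rt) should give 2-methoxy-4,6-bis(triisopropylsilyloxy)benzene-1,3-dicarbaldehyde F2. Desilylation with TBAF buffered by AcOH in THF at 0 °C returns to the route at 6.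

2. Step 5. Transfer of the hindered, β,β-disubstituted alkenyl group from boron to the electron-rich, chelated iminium ion may be slow, or a second annulation may take place at the remaining formyl/hydroxyl pair. The fallback sets out from 5 and forms the same two bonds with an organomagnesium reagent. Addition of 2-methylprop-1-enylmagnesium bromide (1.0 equiv, THF, −78 °C) to one of the two equivalent, unchelated formyl groups should give rac-5-(1-hydroxy-3-methylbut-2-en-1-yl)-6-methoxy-2,4-bis(methoxymethoxy)benzaldehyde F3. Methanolic HCl at 45 °C should then remove both MOM groups and ionise the allylic benzylic alcohol, so that the freed ortho-phenol closes the pyran by cyclodehydration through the same o-quinone methide. This returns to the route at 10.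

3. Step 7. The o-hydroxybenzylic carbinol may dehydrate to the stilbene during handling or on the oxidant, or the free phenol may be oxidised in competition with the carbinol. The fallback sets out from 10 and carries the phenol through the end game as an ether. MOMCl and K2CO3 in DMF should give 5-methoxy-7-(methoxymethoxy)-2,2-dimethyl-2H-chromene-6-carbaldehyde F4. Addition of 12 (1.5 equiv, THF, −20 °C) should give rac-1-[5-methoxy-7-(methoxymethoxy)-2,2-dimethyl-2H-chromen-6-yl]-2-(4-methoxyphenyl)ethan-1-ol F5. Dess–Martin oxidation (NaHCO3, CH2Cl2, 0 °C) should give 1-[5-methoxy-7-(methoxymethoxy)-2,2-dimethyl-2H-chromen-6-yl]-2-(4-methoxyphenyl)ethan-1-one F6. Brief treatment with methanolic HCl at rt removes the MOM group next to the ketone and returns to the route at 14.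

**Further compounds**

F1 | step 2 | 2-hydroxy-4,6-bis(triisopropylsilyloxy)benzene-1,3-dicarbaldehyde | CC(C)[Si](Oc1cc(O[Si](C(C)C)(C(C)C)C(C)C)c(C=O)c(O)c1C=O)(C(C)C)C(C)C
F2 | step 2 | 2-methoxy-4,6-bis(triisopropylsilyloxy)benzene-1,3-dicarbaldehyde | CC(C)[Si](Oc1cc(O[Si](C(C)C)(C(C)C)C(C)C)c(C=O)c(OC)c1C=O)(C(C)C)C(C)C
F3 | step 5 | rac-5-(1-hydroxy-3-methylbut-2-en-1-yl)-6-methoxy-2,4-bis(methoxymethoxy)benzaldehyde | COCOc1cc(OCOC)c(C(O)C=C(C)C)c(OC)c1C=O
F4 | step 7 | 5-methoxy-7-(methoxymethoxy)-2,2-dimethyl-2H-chromene-6-carbaldehyde | COCOc1cc2OC(C)(C)C=Cc2c(OC)c1C=O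
F5 | step 7 | rac-1-[5-methoxy-7-(methoxymethoxy)-2,2-dimethyl-2H-chromen-6-yl]-2-(4-methoxyphenyl)ethan-1-ol | COCOc1cc2OC(C)(C)C=Cc2c(OC)c1C(O)Cc3ccc(OC)cc3
F6 | step 7 | 1-[5-methoxy-7-(methoxymethoxy)-2,2-dimethyl-2H-chromen-6-yl]-2-(4-methoxyphenyl)ethan-1-one | COCOc1cc2OC(C)(C)C=Cc2c(OC)c1C(=O)Cc3ccc(OC)cc3
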